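**Assumption:** C‑7 is the only stereocentre of the target; the methoxy‑bearing carbon made in step 1 is carried as a mixture of epimers until it becomes sp2 in step 6; benzyl 2‑oxopropanoate is taken as purchasable (otherwise one esterification from pyruvic acid); locants C‑1 to C‑8a are the isochromene locants of the target.

**Retrosynthetic overview**
- The pyran ring is closed last: acid unmasks a dihydrofuran (hidden C‑3 ketone and primary alcohol), the ketone enol oxygen closes onto an aminomethylene carbon (C‑1), and the 5‑O‑silyl group falls off.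
- The carbocycle is closed first: a 6‑endo Michael addition of C‑5 onto an ynone (C5–C4a), followed by one‑carbon aminomethylenation at C‑8a.
- The ynone comes from an acyl Sonogashira coupling (C8–C8a) of a C5–C8 acid with a C8a/C4a/C4/C3 alkyne.
- Key bond C6–C7: enantioselective carbene‑catalysed crossed benzoin, the acyl anion (Breslow intermediate) of a silyloxyacetaldehyde adding to the ketone of a pyruvate ester; this sets C‑7, and the butanoate is put on in the same pot.
- The alkyne comes from α‑lithiated 2,3‑dihydrofuran (a masked 4‑hydroxybutanoyl anion) adding to a silylpropynal (C3–C4), then O‑methylation.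

**Step 1**
Reactants: 1 2,3-dihydrofuran; 2 3-(trimethylsilyl)prop-2-ynal
Product: 6 5-(1-methoxyprop-2-yn-1-yl)-2,3-dihydrofuran (racemic), via 5-lithio-2,3-dihydrofuran 3 (not isolated), via lithium propargylic alkoxide 4 (not isolated), via C-silylated methyl ether 5 (not isolated)
Conditions: t-BuLi (1.0 equiv), THF, −78 to 0 °C; 2, −78 °C; MeI, DMPU, −78 °C to rt; then MeOH, K2CO3 (cat.), rt
Reagents that add atoms: iodomethane, CI
Why: α‑Deprotonation of the cyclic enol ether gives a vinyl‑lithium that is a masked 4‑hydroxybutanoyl anion (acyl anion equivalent); its 1,2‑addition to the ynal, in‑situ Williamson O‑methylation of the lithium alkoxide and methanolytic C‑desilylation are standard, and the new carbinol centre (later C‑4) is left racemic because it becomes sp2 in step 6.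

**Step 2**
Reactants: 7 2-[(tert-butyldimethylsilyl)oxy]acetaldehyde; 8 benzyl 2-oxopropanoate (benzyl pyruvate)
Product: 10 benzyl (2R)-2-(butanoyloxy)-4-[(tert-butyldimethylsilyl)oxy]-2-methyl-3-oxobutanoate, via tertiary ketol 9 (not isolated)
Conditions: the appropriate enantiomer of cis-2-(pentafluorophenyl)-5a,10b-dihydro-4H,6H-indeno[2,1-b][1,2,4]triazolo[4,3-d][1,4]oxazin-2-ium tetrafluoroborate, C18H11BF9N3O (10 mol %), i-Pr2NEt (1 equiv), 4 Å sieves, CH2Cl2, 0 °C to rt; then (n-PrCO)2O (3 equiv), DMAP (0.3 equiv), rt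
Reagents that add atoms: butanoic anhydride, CCCC(=O)OC(=O)CCC
Why: Carbene‑catalysed crossed benzoin reaction in which the Breslow intermediate (acyl anion) of aldehyde 7 adds to the activated ketone of α‑keto ester 8, the fused aminoindanol triazolylidene discriminating the ketone faces to set the quaternary carbinol (2R here, which is 7S of the target; the enantiomer of the salt is chosen to deliver this sense, as checked in the first run), and immediate DMAP‑catalysed O‑butanoylation removes the free ketol so that retro‑benzoin cannot erode the ee.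

**Step 3**
Reactants: 10 benzyl (2R)-2-(butanoyloxy)-4-[(tert-butyldimethylsilyl)oxy]-2-methyl-3-oxobutanoate
Product: 11 (2R)-2-(butanoyloxy)-4-[(tert-butyldimethylsilyl)oxy]-2-methyl-3-oxobutanoic acid
Conditions: H2 (1 atm), Pd/C (10 wt %), EtOAc, 0 °C; filtered, concentrated cold, used at once
Reagents that add atoms: none
Why: Hydrogenolysis of the benzyl ester leaves the silyl ether, ketone and butanoate untouched; the β‑keto acid can decarboxylate, hence cold handling and immediate use, and the quaternary stereocentre is not affected.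

**Step 4**
Reactants: 11 (2R)-2-(butanoyloxy)-4-[(tert-butyldimethylsilyl)oxy]-2-methyl-3-oxobutanoic acid; 6 5-(1-methoxyprop-2-yn-1-yl)-2,3-dihydrofuran
Product: 13 (3S)-1-[(tert-butyldimethylsilyl)oxy]-7-(4,5-dihydrofuran-2-yl)-7-methoxy-3-methyl-2,4-dioxohept-5-yn-3-yl butanoate (two epimers at the methoxy carbon), via acid chloride 12 (not isolated)
Conditions: 1-chloro-N,N,2-trimethylprop-1-en-1-amine (1.1 equiv), CH2Cl2, 0 °C; then 6, PdCl2(PPh3)2 (2 mol %), CuI (4 mol %), Et3N (1.5 equiv), THF, rt
Reagents that add atoms: none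
Why: Neutral conversion of the acid into its chloride by the α‑chloroenamine, then copper‑ and palladium‑co‑catalysed acyl Sonogashira coupling with the terminal alkyne forms C8–C8a; the acid chloride has no α‑hydrogen (no ketene, no racemisation) and the amine buffer protects the enol ether.

**Step 5**
Reactants: 13 (3S)-1-[(tert-butyldimethylsilyl)oxy]-7-(4,5-dihydrofuran-2-yl)-7-methoxy-3-methyl-2,4-dioxohept-5-yn-3-yl butanoate
Product: 15 (1S)-3-[(tert-butyldimethylsilyl)oxy]-4-[(4,5-dihydrofuran-2-yl)(methoxy)methyl]-5-[(dimethylamino)methylidene]-1-methyl-2,6-dioxocyclohex-3-en-1-yl butanoate, via cyclohexenedione 14 (not isolated)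
Conditions: Cs2CO3 (1.5 equiv), DMF, 0 °C to rt; then t-BuOCH(NMe2)2 (1.5 equiv), 45 °C
Reagents that add atoms: tert-butoxybis(dimethylamino)methane, CC(C)(C)OC(N(C)C)N(C)C
Why: Proposed new method: carbonate enolises the α‑silyloxy ketone and the enolate carbon (C‑5) closes onto the ynone β‑carbon (C‑4a; 6‑endo‑dig Michael addition, or the same addition after base isomerisation to the allenone), the adduct being drained as a doubly vinylogous carboxylate (14 as its caesium salt) while any O‑cyclised vinylogous ester can revert through the acidic C‑4 hydrogen, and the dienolate is then C‑aminomethylenated at its only free nucleophilic carbon (C‑8a) as 1,3‑diones are; closest known chemistry is the base‑mediated ketone–ynone Michael addition/benzannulation, the 6‑endo‑dig closure of 1,3‑dicarbonyl ynones to γ‑pyrones and enaminone formation with aminal esters; quaternary C‑7 is not touched.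

**Step 6**
Reactants: 15 (1S)-3-[(tert-butyldimethylsilyl)oxy]-4-[(4,5-dihydrofuran-2-yl)(methoxy)methyl]-5-[(dimethylamino)methylidene]-1-methyl-2,6-dioxocyclohex-3-en-1-yl butanoate
Product: 18 (7S)-5-hydroxy-3-(3-hydroxypropyl)-4-methoxy-7-methyl-6,8-dioxo-7,8-dihydro-6H-isochromen-7-yl butanoate (target), via hydroxy ketone 16 (not isolated), via silyl enol ether 17 (not isolated)
Conditions: aq. HCl (1 M), THF, 0 °C to rt
Reagents that add atoms: water, O
Why: Aqueous acid hydrates the dihydrofuran enol ether to the γ‑hydroxy ketone, whose enol oxygen displaces dimethylamine from the aminomethylene carbon (addition–elimination and cyclodehydration, the classical 2‑benzopyrylium/azaphilone pyran closure) so that C‑4 becomes sp2, and the same medium hydrolyses the silyl enol ether to the 5‑hydroxy group; the tertiary butanoate and C‑7 are stable to cold dilute acid.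

**Compound list**
1 | 2,3-dihydrofuran | C1CC=CO1 | starting material
2 | 3-(trimethylsilyl)prop-2-ynal | C[Si](C)(C)C#CC=O | starting material
3 | 5-lithio-2,3-dihydrofuran | [Li]C1=CCCO1 | intermediate
4 | lithium 1-(4,5-dihydrofuran-2-yl)-3-(trimethylsilyl)prop-2-yn-1-olate (racemic) | [Li]OC(C#C[Si](C)(C)C)C1=CCCO1 | intermediate
5 | 5-[1-methoxy-3-(trimethylsilyl)prop-2-yn-1-yl]-2,3-dihydrofuran (racemic) | COC(C#C[Si](C)(C)C)C1=CCCO1 | intermediate
6 | 5-(1-methoxyprop-2-yn-1-yl)-2,3-dihydrofuran (racemic) | COC(C#C)C1=CCCO1 | intermediate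
7 | 2-[(tert-butyldimethylsilyl)oxy]acetaldehyde | CC(C)(C)[Si](C)(C)OCC=O | starting material
8 | benzyl 2-oxopropanoate | CC(=O)C(=O)OCc1ccccc1 | starting material
9 | benzyl (2R)-4-[(tert-butyldimethylsilyl)oxy]-2-hydroxy-2-methyl-3-oxobutanoate | O[C@@](C(=O)CO[Si](C)(C)C(C)(C)C)(C)C(=O)OCc1ccccc1 | intermediate
10 | benzyl (2R)-2-(butanoyloxy)-4-[(tert-butyldimethylsilyl)oxy]-2-methyl-3-oxobutanoate | CCCC(=O)O[C@@](C(=O)CO[Si](C)(C)C(C)(C)C)(C)C(=O)OCc1ccccc1 | intermediate
11 | (2R)-2-(butanoyloxy)-4-[(tert-butyldimethylsilyl)oxy]-2-methyl-3-oxobutanoic acid | CCCC(=O)O[C@@](C(=O)CO[Si](C)(C)C(C)(C)C)(C)C(=O)O | intermediate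
12 | (2R)-4-[(tert-butyldimethylsilyl)oxy]-1-chloro-2-methyl-1,3-dioxobutan-2-yl butanoate | CCCC(=O)O[C@@](C(=O)CO[Si](C)(C)C(C)(C)C)(C)C(Cl)=O | intermediate
13 | (3S)-1-[(tert-butyldimethylsilyl)oxy]-7-(4,5-dihydrofuran-2-yl)-7-methoxy-3-methyl-2,4-dioxohept-5-yn-3-yl butanoate (epimers at the methoxy carbon) | CCCC(=O)O[C@@](C(=O)CO[Si](C)(C)C(C)(C)C)(C)C(=O)C#CC(OC)C1=CCCO1 | intermediate
14 | (1S)-3-[(tert-butyldimethylsilyl)oxy]-4-[(4,5-dihydrofuran-2-yl)(methoxy)methyl]-1-methyl-2,6-dioxocyclohex-3-en-1-yl butanoate (dione tautomer of the vinylogous acid; epimers at the methoxy carbon) | CCCC(=O)O[C@@]1(C)C(=O)CC(C(OC)C2=CCCO2)=C(O[Si](C)(C)C(C)(C)C)C1=O | intermediate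
15 | (1S)-3-[(tert-butyldimethylsilyl)oxy]-4-[(4,5-dihydrofuran-2-yl)(methoxy)methyl]-5-[(dimethylamino)methylidene]-1-methyl-2,6-dioxocyclohex-3-en-1-yl butanoate (epimers at the methoxy carbon) | CCCC(=O)O[C@@]1(C)C(=O)C(=CN(C)C)C(C(OC)C2=CCCO2)=C(O[Si](C)(C)C(C)(C)C)C1=O | intermediate
16 | (1S)-3-[(tert-butyldimethylsilyl)oxy]-5-[(dimethylamino)methylidene]-4-(5-hydroxy-1-methoxy-2-oxopentyl)-1-methyl-2,6-dioxocyclohex-3-en-1-yl butanoate | CCCC(=O)O[C@@]1(C)C(=O)C(=CN(C)C)C(C(OC)C(=O)CCCO)=C(O[Si](C)(C)C(C)(C)C)C1=O | intermediate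
17 | (7S)-5-[(tert-butyldimethylsilyl)oxy]-3-(3-hydroxypropyl)-4-methoxy-7-methyl-6,8-dioxo-7,8-dihydro-6H-isochromen-7-yl butanoate | CCCC(=O)O[C@@]1(C)C(=O)C2=COC(CCCO)=C(OC)C2=C(O[Si](C)(C)C(C)(C)C)C1=O | intermediate
18 | (7S)-5-hydroxy-3-(3-hydroxypropyl)-4-methoxy-7-methyl-6,8-dioxo-7,8-dihydro-6H-isochromen-7-yl butanoate | CCCC(=O)O[C@@]1(C)C(=O)C2=COC(CCCO)=C(OC)C2=C(O)C1=O | target

**Step count:** 6 steps in total (one‑pot sequences counted once). Longest linear sequence: 5 steps (7 and 8 → 10 → 11 → 13 → 15 → 18).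

**Three steps most likely to fail**

Step 5 is the weakest point: the enolate may close through oxygen instead of carbon, or the ynone may only isomerise. The fallback sets out from 13 and comes back at 14. Conjugate addition of benzenethiol (PhSH, Et3N cat., CH2Cl2, 0 °C) to the ynone gives the β‑sulfanyl enone (3S)-1-[(tert-butyldimethylsilyl)oxy]-7-(4,5-dihydrofuran-2-yl)-7-methoxy-3-methyl-2,4-dioxo-6-(phenylsulfanyl)hept-5-en-3-yl butanoate F3, which can no longer isomerise at the propargylic position. Cs2CO3 in DMF then closes the ring by enolate addition–elimination with loss of thiolate, which also returns any O‑adduct to the manifold, and gives 14. This is aminomethylenated as in step 5.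

Step 4 is next: the β‑keto acid 11 may decarboxylate, or its hindered chloride may couple poorly. The fallback sets out from 11 and comes back at 13. Cold carbodiimide esterification with ethanethiol (EDC hydrochloride, DMAP cat., CH2Cl2, −10 °C) gives the bench‑stable thioester S-ethyl (2R)-2-(butanoyloxy)-4-[(tert-butyldimethylsilyl)oxy]-2-methyl-3-oxobutanethioate F2. This is coupled with alkyne 6 under thioester–alkyne cross‑coupling conditions (PdCl2(dppf), tri(2-furyl)phosphine, CuI, Et3N, DMF, 50 °C) to give 13 without passing through an acid chloride.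

Step 2 is third: the crossed benzoin may give low ee or poor chemoselectivity with this particular aldehyde and pyruvate pair. The fallback sets out from 7 and comes back at 9. SnCl2‑catalysed Roskamp homologation of 7 with benzyl 2‑diazopropanoate gives the β‑keto ester benzyl 4-[(tert-butyldimethylsilyl)oxy]-2-methyl-3-oxobutanoate F1. Enantioselective α‑hydroxylation (cumene hydroperoxide, N‑benzylcinchoninium or N‑benzylcinchonidinium chloride, whichever leads to the 2R series, as phase‑transfer catalyst, K2HPO4, toluene, 0 °C) then gives ketol 9, which is butanoylated to 10 as in step 2. The ee can be raised by recrystallising an ammonium salt of acid 11.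

**Further compounds**
F1 | step 2 | benzyl 4-[(tert-butyldimethylsilyl)oxy]-2-methyl-3-oxobutanoate (racemic) | CC(C(=O)CO[Si](C)(C)C(C)(C)C)C(=O)OCc1ccccc1
F2 | step 4 | S-ethyl (2R)-2-(butanoyloxy)-4-[(tert-butyldimethylsilyl)oxy]-2-methyl-3-oxobutanethioate | CCCC(=O)O[C@@](C(=O)CO[Si](C)(C)C(C)(C)C)(C)C(=O)SCC
F3 | step 5 | (3S)-1-[(tert-butyldimethylsilyl)oxy]-7-(4,5-dihydrofuran-2-yl)-7-methoxy-3-methyl-2,4-dioxo-6-(phenylsulfanyl)hept-5-en-3-yl butanoate | CCCC(=O)O[C@@](C(=O)CO[Si](C)(C)C(C)(C)C)(C)C(=O)C=C(Sc1ccccc1)C(OC)C1=CCCO1
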